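**Retrosynthesis**
- The depsidone lactone (C–O) bond is formed last, by photocatalytic arene radical-cation C–H lactonisation of a diaryl-ether carboxylic acid. Ring closure at C-6 is favoured because that carbon is para to the chroman O.
- The diaryl ether comes from a Smiles O→O aryl shift of a depside whose ester-bearing carbon (C-7) is para to the chromanone C=O.
- The depside is 4-O-Bn-3-formylorsellinic acid esterified with 7-hydroxy-2,2,5-trimethylchroman-4-one. The 3-CHO is placed by 2-OH-directed Mg ortho-formylation.
- Ring order: arene A (Michael/Claisen annulation, then aromatisation); arene B (same annulation, then aromatisation); the chromanone pyran ring (Kabbe); the depside ester; the diaryl ether (Smiles); the 7-membered lactone (radical step).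

Assumption: mollicellin B has no stereocentre (the C(CH3)2 carbon is achiral), so no enantiocontrol is needed.

**Step 1**
Reactants: 1 methyl acetoacetate; 2 methyl (E)-crotonate
Product: 3 methyl 6-methyl-2,4-dioxocyclohexane-1-carboxylate
Conditions: NaOMe, MeOH, reflux; then HCl workup
Reagents that add atoms: none
Why: Michael addition of the acetoacetate enolate to crotonate, then Claisen (Dieckmann-type) closure of the acetyl CH3 onto the ester, gives the 1,3-dione. The ring carbons carry the correct Me and CO2Me relationship for an orsellinate.

**Step 2**
Reactants: 3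
Product: 4 methyl orsellinate (methyl 2,4-dihydroxy-6-methylbenzoate)
Conditions: I2 (2.2 equiv), MeOH, reflux
Reagents that add atoms: none
Why: α-Iodination of the dione enol followed by loss of HI and tautomerisation aromatises the ring (one dehydrogenation, dione to resorcinol).

**Step 3**
Reactants: 4
Product: 5 methyl 4-(benzyloxy)-2-hydroxy-6-methylbenzoate
Conditions: BnBr (1.0 equiv), K2CO3, acetone, reflux
Reagents that add atoms: benzyl bromide, BrCc1ccccc1
Why: The 2-OH is chelated to the ester C=O and the 4-OH is more acidic, so Williamson etherification is selective for O-4.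

**Step 4**
Reactants: 5
Product: 6 4-(benzyloxy)-2-hydroxy-6-methylbenzoic acid
Conditions: KOH, EtOH/H2O, reflux; then 2 M HCl
Reagents that add atoms: none
Why: Saponification of the hindered methyl ester; the aryl benzyl ether and the chelated phenol are untouched.

**Step 5**
Reactants: 7 acetylacetone; 2 methyl (E)-crotonate
Product: 8 4-acetyl-5-methylcyclohexane-1,3-dione
Conditions: NaOMe, MeOH, reflux; then HCl
Reagents that add atoms: none
Why: The same Michael/Claisen annulation as step 1, with acetylacetone in place of the ketoester, puts an acetyl group where the ester was.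

**Step 6**
Reactants: 8
Product: 9 1-(2,4-dihydroxy-6-methylphenyl)ethan-1-one
Conditions: I2 (2.2 equiv), MeOH, reflux
Reagents that add atoms: none
Why: Iodination/dehydroiodination aromatises the dione, as in step 2.

**Step 7**
Reactants: 9; 10 acetone
Product: 11 7-hydroxy-2,2,5-trimethylchroman-4-one
Conditions: acetone (excess), pyrrolidine (0.5 equiv), PhMe, reflux, Dean–Stark
Reagents that add atoms: none (pyrrolidine is a catalyst)
Why: Kabbe condensation builds the 2,2-dimethylchromanone; only the 2'-OH, which is ortho to the acyl group, cyclises, and the 4'-OH stays free.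

**Step 8**
Reactants: 6; 11
Product: 12 depside, 2-hydroxy-4-benzyloxy-6-methylbenzoate ester of the 7-OH of chromanone 11
Conditions: (CF3CO)2O, PhMe, 0 °C to rt; then add 11, 40 °C; NaHCO3/MeOH workup
Reagents that add atoms: none (the trifluoroacetyl groups are lost)
Why: Mixed-anhydride (trifluoroacetic anhydride-mediated) esterification of a hindered salicylic acid with an unhindered phenol, followed by removal of any O-trifluoroacetyl on the 2-OH.

**Step 9**
Reactants: 12
Product: 13 3-formyl depside
Conditions: MgCl2, Et3N, (CH2O)n, MeCN, 60–80 °C
Reagents that add atoms: paraformaldehyde, C=O (supplies the CHO carbon)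
Why: Mg-phenoxide-directed ortho-formylation goes only to C-3, the sole free position ortho to the 2-OH, so the regiochemistry is fixed.

**Step 10**
Reactants: 13
Product: 14 2-aryloxy-3-formyl-4-benzyloxy-6-methylbenzoic acid (Smiles product)
Conditions: Cs2CO3, DMF, 90 °C; then 1 M HCl
Reagents that add atoms: none
Why: Smiles (O→O aryl migration) rearrangement: the 2-phenoxide attacks the ipso carbon C-7 of the chromanone, which is para to the ketone. It goes through a 6-membered spiro Meisenheimer complex and expels the carboxylate, converting the ester into the diaryl ether.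

**Step 11**
Reactants: 14
Product: 15 4-O-benzyl depsidone
Conditions: Mes-Acr+-Me ClO4– (5 mol %), Co(dmgH)2pyCl (5 mol %), NaOAc (1 equiv), MeCN/HFIP 9:1, blue LEDs, N2, rt (H2 evolved)
Reagents that add atoms: none
Why: Proposed new method: the excited acridinium oxidises the electron-rich chromanone arene (or the carboxylate) to its radical cation or aroyloxy radical. The tethered CO2(–) adds at C-6, which is para to the chroman O and ortho to the aryloxy O. Cobaloxime then removes H•/e– to re-aromatise with H2 loss. The ipso carbon C-7 is meta to the chroman O and para to the C=O, so it is disfavoured. The closest known reaction is photocatalytic dehydrogenative C–H lactonisation of 2-arylbenzoic acids to benzocoumarins via arene radical cations; the 7-membered depsidone ring is the new feature.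

**Step 12**
Reactants: 15
Product: 16 mollicellin B
Conditions: H2 (1 atm), 10% Pd/C, EtOAc, rt, 1–2 h (stop at completion)
Reagents that add atoms: none (toluene is lost)
Why: Hydrogenolysis of the aryl benzyl ether ortho to the chelated CHO; the aryl aldehyde, aryl ketone and lactone survive short, mild hydrogenolysis.

**Compound list**
1 | methyl acetoacetate | CC(=O)CC(=O)OC | starting material
2 | methyl (E)-crotonate | C/C=C/C(=O)OC | starting material
3 | methyl 6-methyl-2,4-dioxocyclohexane-1-carboxylate | COC(=O)C1C(C)CC(=O)CC1=O | intermediate
4 | methyl orsellinate | COC(=O)c1c(C)cc(O)cc1O | intermediate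
5 | methyl 4-(benzyloxy)-2-hydroxy-6-methylbenzoate | COC(=O)c1c(C)cc(OCc2ccccc2)cc1O | intermediate
6 | 4-(benzyloxy)-2-hydroxy-6-methylbenzoic acid | Cc1cc(OCc2ccccc2)cc(O)c1C(=O)O | intermediate
7 | acetylacetone | CC(=O)CC(C)=O | starting material
8 | 4-acetyl-5-methylcyclohexane-1,3-dione | CC(=O)C1C(C)CC(=O)CC1=O | intermediate
9 | 1-(2,4-dihydroxy-6-methylphenyl)ethanone | CC(=O)c1c(C)cc(O)cc1O | intermediate
10 | acetone | CC(C)=O | starting material
11 | 7-hydroxy-2,2,5-trimethylchroman-4-one | Cc1cc(O)cc2c1C(=O)CC(C)(C)O2 | intermediate
12 | depside | Cc1cc(OCc2ccccc2)cc(O)c1C(=O)Oc1cc(C)c2c(c1)OC(C)(C)CC2=O | intermediate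
13 | 3-formyl depside | Cc1cc(OCc2ccccc2)c(C=O)c(O)c1C(=O)Oc1cc(C)c2c(c1)OC(C)(C)CC2=O | intermediate
14 | diaryl-ether carboxylic acid | Cc1cc(OCc2ccccc2)c(C=O)c(Oc2cc(C)c3c(c2)OC(C)(C)CC3=O)c1C(=O)O | intermediate
15 | 4-O-benzyl depsidone | Cc1cc(OCc2ccccc2)c(C=O)c2c1C(=O)Oc1c(C)c3c(cc1O2)OC(C)(C)CC3=O | intermediate
16 | mollicellin B | Cc1cc(O)c(C=O)c2c1C(=O)Oc1c(C)c3c(cc1O2)OC(C)(C)CC3=O | target

**Totals**
- Total steps: 12.
- Longest linear sequence: 9 (steps 1, 2, 3, 4, 8, 9, 10, 11, 12).
- The target has no stereocentres, so nothing needs to be set or preserved.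

**Three steps most likely to fail**
1. **Step 11 (radical lactonisation).** Risks are closure at C-8 instead of C-6, and protodecarboxylation.
   - Fallback: brominate 14 at C-6 with NBS, then close the lactone with CuI/phenanthroline/Cs2CO3 (Ullmann-type C–O coupling).
2. **Step 10 (Smiles).** The phenoxide is weakened by the ortho CHO and ester, and the para-acyl activation is only moderate.
   - Fallback: convert phenol 11 to its triflate and couple it with the 2-OH of the methyl ester of the 3-formyl ring-A acid (Pd/tBuBrettPhos, Cs2CO3), then hydrolyse the ester with Me3SnOH.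
3. **Step 9 (formylation).** The conditions may cause retro-oxa-Michael opening or α-hydroxymethylation of the chromanone.
   - Fallback: place the C-3 carbon at the dione stage by condensing 3 with DMF-DMA, then aromatise and carry the formyl group through.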